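**Strategy.** The oxolane ring (O1, C2–C5) is closed last by inserting O1. Both ring C–O bonds are benzylic to 4-hydroxy-3,5-dimethoxyphenyl groups, so C2 and C5 are each reachable from a p-quinone methide, and the twofold axis through O1 and the C3–C4 midpoint lets one water molecule bridge two identical methide carbons. The precursor is an acyclic (2R,3R)-2,3-bis(arylmethyl)butane-1,4-diyl diacetate without benzylic oxygen: Ag2O dehydrogenates both phenols, then water forms C2–O1 and O1–C5, and C2/C5 settle all-trans under control of C3/C4. C3–C4 and its configuration come from an auxiliary-controlled oxidative enolate homocoupling.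

Key step: step 6

Remark: the oxolane is numbered O1, C2–C5 (aryl groups on C2 and C5, CH2OH groups on C3 and C4); the target SMILES corresponds to the all-trans (2S,3R,4R,5S) isomer, and sinapic acid and (S)-4-isopropyloxazolidin-2-one are taken as commercial.

**Route**

Step 1
Reactants: 1 sinapic acid [(E)-3-(4-hydroxy-3,5-dimethoxyphenyl)prop-2-enoic acid]
Product: 2 3-(4-hydroxy-3,5-dimethoxyphenyl)propanoic acid
Conditions: H2 (1 atm), 10% Pd/C, MeOH, rt
Reagents that add atoms: none
Why: Heterogeneous catalytic hydrogenation of the cinnamic C=C bond; arene, phenol and acid are inert under these conditions and no stereocentre is formed.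

Step 2
Reactants: 2 3-(4-hydroxy-3,5-dimethoxyphenyl)propanoic acid; 3 (S)-4-isopropyloxazolidin-2-one
Product: 5 4-{3-[(4S)-4-isopropyl-2-oxooxazolidin-3-yl]-3-oxopropyl}-2,6-dimethoxyphenyl pivalate, via mixed pivalic anhydride 4 (not isolated)
Conditions: t-BuCOCl (2.2 equiv), Et3N (3.5 equiv), THF, −20 °C to rt; then LiCl (1.1 equiv), 3 (1.05 equiv), rt
Reagents that add atoms: pivaloyl chloride CC(C)(C)C(=O)Cl
Why: Mixed-anhydride N-acylation of an oxazolidinone (LiCl/Et3N variant); the carboxylate forms the mixed anhydride first, the excess acid chloride (far more electrophilic than that anhydride) caps the phenol as a hindered pivalate, and the oxazolidinone then attacks the unhindered carbonyl of 4, the stereocentre of 3 being untouched.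

Step 3
Reactants: 5 4-{3-[(4S)-4-isopropyl-2-oxooxazolidin-3-yl]-3-oxopropyl}-2,6-dimethoxyphenyl pivalate (two molecules)
Product: 7 (2R,3R)-2,3-bis[(3,5-dimethoxy-4-pivaloyloxyphenyl)methyl]-1,4-bis[(4S)-4-isopropyl-2-oxooxazolidin-3-yl]butane-1,4-dione, via lithium Z-enolate 6 (not isolated)
Conditions: LiN(iPr)2 (1.1 equiv), THF, −78 °C; then TiCl4 (1.1 equiv), CH2Cl2, −78 °C to rt
Reagents that add atoms: none
Why: Oxidative homocoupling of a chiral imide enolate: the chelated Z-enolate is transmetallated to a tetravalent titanium enolate, which is oxidised by one electron (leaving trivalent titanium) and couples at the α-carbons; the isopropyl group of each auxiliary shields one enolate face, so bond formation on the open faces should set both new centres as R (C3 and C4 of the target), and the hindered aryl pivalates, which have no α-hydrogen, are inert to the amide base at −78 °C.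

Step 4
Reactants: 7 (2R,3R)-2,3-bis[(3,5-dimethoxy-4-pivaloyloxyphenyl)methyl]-1,4-bis[(4S)-4-isopropyl-2-oxooxazolidin-3-yl]butane-1,4-dione
Product: 8 (2R,3R)-2,3-bis[(4-hydroxy-3,5-dimethoxyphenyl)methyl]butane-1,4-diol
Conditions: LiAlH4 (excess), THF, 0 °C to rt; then aqueous potassium sodium tartrate
Reagents that add atoms: none
Why: Hydride reductive cleavage of both N-acyl oxazolidinones to primary alcohols (auxiliary 3 is released) and of both aryl pivalates to phenols in one operation; hydride attack on the imide carbonyl is faster than enolisation, so the α-stereocentres should be preserved.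

Step 5
Reactants: 8 (2R,3R)-2,3-bis[(4-hydroxy-3,5-dimethoxyphenyl)methyl]butane-1,4-diol
Product: 9 (2R,3R)-2,3-bis[(4-hydroxy-3,5-dimethoxyphenyl)methyl]butane-1,4-diyl diacetate
Conditions: vinyl acetate (10 equiv), immobilised Candida antarctica lipase B, THF, 40 °C
Reagents that add atoms: vinyl acetate CC(=O)OC=C
Why: Lipase-catalysed irreversible transesterification; the acyl-enzyme transfers acetyl to the two primary aliphatic hydroxyls but not to the phenols, and no stereocentre is touched.

Step 6
Reactants: 9 (2R,3R)-2,3-bis[(4-hydroxy-3,5-dimethoxyphenyl)methyl]butane-1,4-diyl diacetate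
Product: 12 [(2S,3R,4R,5S)-2,5-bis(4-hydroxy-3,5-dimethoxyphenyl)oxolane-3,4-diyl]bis(methylene) diacetate, via bis-quinone methide 10 (not isolated), via hydroxy quinone methide 11 (not isolated)
Conditions: Ag2O (5 equiv), dry CH2Cl2 (0.01 M), rt, dark; filtration; then THF–H2O (4:1), TsOH·H2O (0.1 equiv), 0 °C to rt until the diastereomers have converged
Reagents that add atoms: water O
Why: Ag2O oxidises each 4-alkyl-2,6-dimethoxyphenol by two electrons (the phenoxyl radical, blocked at both ortho positions by OMe, can only disproportionate) to the p-quinone methide 10; acid-catalysed 1,6-addition of water to one methide gives the p-hydroxybenzyl alcohol 11, whose hydroxyl adds 1,6 to the second methide and rearomatises that ring. The closest known reactions are the Ag2O dehydrogenation of p-alkylphenols to quinone methides followed by oxa-1,6-addition, and the water-bridged closure of 8–8′-linked bis-quinone methides that arise on dehydrodimerisation of γ-acylated sinapyl alcohols. The oxolane closes in the 5-exo-trig mode, the oxygen attacking the exocyclic methide carbon, so that C2–O1 and O1–C5 are both made in this step. C2 and C5 are controlled by C3 and C4: both benzylic C–O bonds ionise reversibly through the p-hydroxybenzyl cation under the acid, so each aryl group should settle trans to the neighbouring CH2OAc group, which with the fixed (3R,4R) centres is the all-trans (2S,5S) isomer. The step needs O- over C-alkylation (Friedel–Crafts closure to an aryltetralin), no trapping by the side-chain oxygens and no over-oxidation to aryl ketones: full oxidation to 10 before water is admitted leaves no nucleophilic arene, removal of the oxidant before hydration excludes further oxidation, and the acetates block the primary oxygens.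

Step 7
Reactants: 12 [(2S,3R,4R,5S)-2,5-bis(4-hydroxy-3,5-dimethoxyphenyl)oxolane-3,4-diyl]bis(methylene) diacetate
Product: 13 huazhongilexin [(2S,3R,4R,5S)-2,5-bis(4-hydroxy-3,5-dimethoxyphenyl)oxolane-3,4-diyl]dimethanol
Conditions: K2CO3 (0.2 equiv), MeOH, 0 °C to rt; neutralised with solid NH4Cl
Reagents that add atoms: none
Why: Base-catalysed methanolysis (transesterification) removes both acetates; mild base at or below rt should not open the p-hydroxybenzylic ether, and acid, which could isomerise the free diol to a furofuran, is avoided.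

**Compound list**

1 | sinapic acid, (E)-3-(4-hydroxy-3,5-dimethoxyphenyl)prop-2-enoic acid | COc1cc(/C=C/C(=O)O)cc(OC)c1O | starting material
2 | 3-(4-hydroxy-3,5-dimethoxyphenyl)propanoic acid | COc1cc(CCC(=O)O)cc(OC)c1O | intermediate
3 | (S)-4-isopropyloxazolidin-2-one | CC(C)[C@H]1COC(=O)N1 | starting material
4 | 3-(3,5-dimethoxy-4-pivaloyloxyphenyl)propanoic pivalic anhydride | COc1cc(CCC(=O)OC(=O)C(C)(C)C)cc(OC)c1OC(=O)C(C)(C)C | intermediate (not isolated)
5 | 4-{3-[(4S)-4-isopropyl-2-oxooxazolidin-3-yl]-3-oxopropyl}-2,6-dimethoxyphenyl pivalate | COc1cc(CCC(=O)N2[C@@H](C(C)C)COC2=O)cc(OC)c1OC(=O)C(C)(C)C | intermediate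
6 | lithium (Z)-enolate of 5 | [Li+].[O-]/C(=C\Cc1cc(OC)c(OC(=O)C(C)(C)C)c(OC)c1)N1[C@@H](C(C)C)COC1=O | intermediate (not isolated)
7 | (2R,3R)-2,3-bis[(3,5-dimethoxy-4-pivaloyloxyphenyl)methyl]-1,4-bis[(4S)-4-isopropyl-2-oxooxazolidin-3-yl]butane-1,4-dione | COc1cc(C[C@@H](C(=O)N2[C@@H](C(C)C)COC2=O)[C@H](C(=O)N2[C@@H](C(C)C)COC2=O)Cc2cc(OC)c(OC(=O)C(C)(C)C)c(OC)c2)cc(OC)c1OC(=O)C(C)(C)C | intermediate
8 | (2R,3R)-2,3-bis[(4-hydroxy-3,5-dimethoxyphenyl)methyl]butane-1,4-diol | COc1cc(C[C@@H](CO)[C@H](CO)Cc2cc(OC)c(O)c(OC)c2)cc(OC)c1O | intermediate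
9 | (2R,3R)-2,3-bis[(4-hydroxy-3,5-dimethoxyphenyl)methyl]butane-1,4-diyl diacetate | COc1cc(C[C@@H](COC(C)=O)[C@H](COC(C)=O)Cc2cc(OC)c(O)c(OC)c2)cc(OC)c1O | intermediate
10 | (2R,3R)-2,3-bis[(3,5-dimethoxy-4-oxocyclohexa-2,5-dien-1-ylidene)methyl]butane-1,4-diyl diacetate (bis-quinone methide) | COC1=CC(=C[C@@H](COC(C)=O)[C@H](COC(C)=O)C=C2C=C(OC)C(=O)C(OC)=C2)C=C(OC)C1=O | intermediate (not isolated)
11 | mono-hydrated quinone methide, drawn as the (S)-carbinol epimer that closes to 12 (the other epimer re-enters through 10) | COc1cc([C@@H](O)[C@@H](COC(C)=O)[C@H](COC(C)=O)C=C2C=C(OC)C(=O)C(OC)=C2)cc(OC)c1O | intermediate (not isolated)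
12 | [(2S,3R,4R,5S)-2,5-bis(4-hydroxy-3,5-dimethoxyphenyl)oxolane-3,4-diyl]bis(methylene) diacetate | COc1cc([C@H]2O[C@H](c3cc(OC)c(O)c(OC)c3)[C@@H](COC(C)=O)[C@@H]2COC(C)=O)cc(OC)c1O | intermediate
13 | huazhongilexin, [(2S,3R,4R,5S)-2,5-bis(4-hydroxy-3,5-dimethoxyphenyl)oxolane-3,4-diyl]dimethanol | COc1cc([C@H]2O[C@H](c3cc(OC)c(O)c(OC)c3)[C@@H](CO)[C@@H]2CO)cc(OC)c1O | target

**Totals.** Total step count: 7. Longest linear sequence: 7 steps (from sinapic acid 1).

**Steps most likely to fail**

Step 6 (key step). What may go wrong: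
- C-alkylation instead of O-alkylation, i.e. Friedel–Crafts attack of the rearomatised arene of 11 on the remaining methide.
- Tautomerisation of a methide to the styrene, which would erase the C3/C4 configuration.
- Migration of an acetyl group from a primary oxygen to the new benzylic oxygen.
- Incomplete equilibration of C2/C5 to the all-trans array.

The fallback sets out from 9 and comes back at 12; it separates oxidation from ring closure. Oxidation of 9 with DDQ (2.2 equiv) in MeOH–CH2Cl2 at 0 °C should capture each methide with methanol as it forms, giving the stable, purifiable (2R,3R)-2,3-bis[(4-hydroxy-3,5-dimethoxyphenyl)(methoxy)methyl]butane-1,4-diyl diacetate F1 (benzylic epimers). Catalytic camphorsulfonic acid in wet MeCN at rt should then ionise the benzylic methyl ethers, so that water is taken up and the ring closes by SN1 etherification under the same thermodynamic control, with loss of methanol, to give 12.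

Step 3. What may go wrong: poor facial selectivity in the radical-type C–C coupling (formation of the heterochiral R,S dimer) and low conversion through competing quenching of the enolate. The fallback sets out from 5 and comes back at 8; it builds C3–C4 by two polar steps.
- Auxiliary-controlled enolate alkylation of 5 (NaN(SiMe3)2, THF, −78 °C; tert-butyl bromoacetate) should give tert-butyl (3R)-3-[(3,5-dimethoxy-4-pivaloyloxyphenyl)methyl]-4-[(4S)-4-isopropyl-2-oxooxazolidin-3-yl]-4-oxobutanoate F2.
- LiBH4/MeOH (THF, 0 °C) should cleave the imide to tert-butyl (3R)-4-hydroxy-3-[(3,5-dimethoxy-4-pivaloyloxyphenyl)methyl]butanoate F3.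
- TsOH (toluene, 60 °C) should lactonise F3 to 4-{[(3R)-5-oxooxolan-3-yl]methyl}-2,6-dimethoxyphenyl pivalate F4.
- The lithium enolate of F4 (LiN(SiMe3)2, THF, −78 °C) should add to commercial 4-benzyloxy-3,5-dimethoxybenzaldehyde anti to the existing ring substituent, giving the 3,4-trans aldol lactone 4-{[4-[(4-benzyloxy-3,5-dimethoxyphenyl)(hydroxy)methyl]-5-oxooxolan-3-yl]methyl}-2,6-dimethoxyphenyl pivalate F5 (carbinol epimers).
- Hydrogenolysis (H2, Pd/C, AcOH, cat. HClO4) should remove the benzylic hydroxyl and the O-benzyl group to give 4-{[(3R,4R)-4-[(4-hydroxy-3,5-dimethoxyphenyl)methyl]-5-oxooxolan-3-yl]methyl}-2,6-dimethoxyphenyl pivalate F6.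
- LiAlH4 (THF, 0 °C to rt) should reduce the lactone and cleave the pivalate to give 8.

Step 5. What may go wrong: slow or incomplete enzymatic acylation of the hindered, β-branched primary hydroxyls, leaving a monoacetate. The fallback sets out from 8 and comes back at 9; it over-acylates and then differentiates chemically. Peracetylation (Ac2O, pyridine, cat. 4-dimethylaminopyridine, rt) should give (2R,3R)-2,3-bis[(4-acetoxy-3,5-dimethoxyphenyl)methyl]butane-1,4-diyl diacetate F7. Aminolysis with pyrrolidine (2.2 equiv, CH2Cl2, 0 °C) should then cleave only the two aryl acetates, which are far better acyl donors than the alkyl acetates, to give 9.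

**Further compounds**

F1 | step 6 | (2R,3R)-2,3-bis[(4-hydroxy-3,5-dimethoxyphenyl)(methoxy)methyl]butane-1,4-diyl diacetate (benzylic epimers) | COc1cc(C(OC)[C@@H](COC(C)=O)[C@H](COC(C)=O)C(OC)c2cc(OC)c(O)c(OC)c2)cc(OC)c1O
F2 | step 3 | tert-butyl (3R)-3-[(3,5-dimethoxy-4-pivaloyloxyphenyl)methyl]-4-[(4S)-4-isopropyl-2-oxooxazolidin-3-yl]-4-oxobutanoate | COc1cc(C[C@H](CC(=O)OC(C)(C)C)C(=O)N2[C@@H](C(C)C)COC2=O)cc(OC)c1OC(=O)C(C)(C)C
F3 | step 3 | tert-butyl (3R)-4-hydroxy-3-[(3,5-dimethoxy-4-pivaloyloxyphenyl)methyl]butanoate | COc1cc(C[C@H](CC(=O)OC(C)(C)C)CO)cc(OC)c1OC(=O)C(C)(C)C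
F4 | step 3 | 4-{[(3R)-5-oxooxolan-3-yl]methyl}-2,6-dimethoxyphenyl pivalate | COc1cc(C[C@H]2COC(=O)C2)cc(OC)c1OC(=O)C(C)(C)C
F5 | step 3 | 3,4-trans aldol lactone 4-{[4-[(4-benzyloxy-3,5-dimethoxyphenyl)(hydroxy)methyl]-5-oxooxolan-3-yl]methyl}-2,6-dimethoxyphenyl pivalate (carbinol epimers) | COc1cc(C[C@H]2COC(=O)[C@@H]2C(O)c2cc(OC)c(OCc3ccccc3)c(OC)c2)cc(OC)c1OC(=O)C(C)(C)C
F6 | step 3 | 4-{[(3R,4R)-4-[(4-hydroxy-3,5-dimethoxyphenyl)methyl]-5-oxooxolan-3-yl]methyl}-2,6-dimethoxyphenyl pivalate | COc1cc(C[C@H]2COC(=O)[C@@H]2Cc2cc(OC)c(O)c(OC)c2)cc(OC)c1OC(=O)C(C)(C)C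
F7 | step 5 | (2R,3R)-2,3-bis[(4-acetoxy-3,5-dimethoxyphenyl)methyl]butane-1,4-diyl diacetate | COc1cc(C[C@@H](COC(C)=O)[C@H](COC(C)=O)Cc2cc(OC)c(OC(C)=O)c(OC)c2)cc(OC)c1OC(C)=O
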